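**Assumption:** the target has no sp3 stereocentres. Its only stereo-element is the E-trisubstituted alkene, in which the pyranone-CH2 and the CH3 are cis and the CH2 and the (CH2)6Ph chain are trans. (6-Bromohexyl)benzene, ethyl 2-methylacetoacetate and methoxyacetyl chloride are taken as commercial.

## Retrosynthetic overview
- Target **1** is cut at the sp3–sp2 bond between the pyranone 6-CH2 and the alkene CH. This gives the lateral (6-CH3-derived) zinc dienolate of 3,4-dimethoxy-5,6-dimethyl-2-pyranone **2** plus the (E)-alkenyl iodide **3**, joined by Negishi coupling.
- **3** comes from Zr-catalysed methylalumination (syn-carbometalation) of 8-phenyloct-1-yne **11** followed by I2. **11** comes from (6-bromohexyl)benzene **9**.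
- The pyranone ring is built by a Dieckmann cyclisation of the enol ester **6** (from ethyl 2-methylacetoacetate **4** and methoxyacetyl chloride **5**) to give **7**, then O-methylation. The 3-OMe comes in with the acid chloride, so no C3 oxidation is needed.
- Order of events: the ring is formed first (steps 1–3), the alkene geometry is set in step 5, and the two fragments are joined last (step 6).

## Route

**Step 1**
Reactants: **4** ethyl 2-methylacetoacetate; **5** methoxyacetyl chloride
Product: **6** ethyl (Z)-3-(2-methoxyacetoxy)-2-methylbut-2-enoate
Conditions: NaH, THF, 0 °C; then **5**, 0 °C → rt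
Reagents that add atoms: none beyond the reactants
Why: The chelated (Z)-sodium enolate of an α-substituted β-ketoester is acylated on oxygen by a hard acid chloride (O-acylation). The enol-ester C=C geometry, with O-acyl cis to CO2Et, is the one needed for ring closure.

**Step 2**
Reactants: **6**
Product: **7** 4-hydroxy-3-methoxy-5,6-dimethyl-2H-pyran-2-one
Conditions: LiHMDS (1.1 equiv), THF, −78 °C → 0 °C; aqueous HCl work-up
Reagents that add atoms: none
Why: Deprotonation of the acidic OCH2 group of the methoxyacetate gives an ester enolate. This undergoes 6-exo Dieckmann attack on the cis CO2Et and loses EtO–, forming the lactone ring; the product is trapped as the stable 4-oxido-pyranone (Dieckmann / intramolecular Claisen). No stereocentre is formed.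

**Step 3**
Reactants: **7**
Product: **2** 3,4-dimethoxy-5,6-dimethyl-2H-pyran-2-one
Conditions: **8**, K2CO3, acetone, reflux
Reagents that add atoms: **8** dimethyl sulfate, COS(=O)(=O)OC
Why: O-methylation of the vinylogous acid anion. C3 and C5 are already substituted, so O-alkylation is strongly favoured.

**Step 4**
Reactants: **9** (6-bromohexyl)benzene
Product: **11** 8-phenyloct-1-yne
Conditions: **10**, DMSO, rt
Reagents that add atoms: **10** lithium acetylide–ethylenediamine complex, [Li+].[C-]#C.NCCN (adds C2H)
Why: SN2 displacement of a primary bromide by acetylide gives the terminal alkyne; the phenyl ring is inert.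

**Step 5**
Reactants: **11**
Product: **3** [(E)-8-iodo-7-methyloct-7-en-1-yl]benzene
Conditions: **12**, cat. Cp2ZrCl2 (0.2 equiv), ClCH2CH2Cl, rt; then **13**, THF, −30 °C → rt
Reagents that add atoms: **12** trimethylaluminum, C[Al](C)C (adds CH3); **13** iodine, II (adds I)
Why: Negishi carboalumination adds Me and Al syn across the terminal alkyne, with Me going to the internal carbon. Iodinolysis then replaces Al with I with retention, so I is cis to Me and trans to the chain. This sets the E geometry directly.

**Step 6**
Reactants: **2**; **3**
Product: **1** lehualide E
Conditions: **2** + LDA (1.0 equiv), THF, −78 °C, 30 min; ZnCl2 (1.1 equiv), −78 → 0 °C; then **3** (1.2 equiv), Pd(PPh3)4 (5 mol %), THF, 0 → 50 °C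
Reagents that add atoms: none (LDA, ZnCl2 and the Pd catalyst leave no atoms)
Why: LDA selectively deprotonates the 6-CH3, which is vinylogous to the lactone C=O through C6=C5–C4=C3–C2=O; the 5-CH3 is not conjugated and stays intact. Transmetalation to zinc followed by Pd-catalysed Negishi coupling with the alkenyl iodide proceeds with retention of alkene geometry, so the E-olefin from step 5 is carried through unchanged.
Proposed new method: the zinc dienolate of a 6-methyl-2-pyranone is coupled as a heterobenzylic / Reformatsky-type nucleophile with an alkenyl iodide. The closest known chemistry is Negishi coupling of benzylzinc reagents and Pd-catalysed coupling of Reformatsky reagents with alkenyl halides. The main risks are C3 or C5 reactivity of the dienolate and alkene migration into conjugation.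

## Compound list
1 | lehualide E | COc1c(C)c(C/C=C(\C)CCCCCCc2ccccc2)oc(=O)c1OC | target
2 | 3,4-dimethoxy-5,6-dimethyl-2H-pyran-2-one | COC1=C(OC)C(C)=C(C)OC1=O | intermediate
3 | [(E)-8-iodo-7-methyloct-7-en-1-yl]benzene | I/C=C(\C)CCCCCCc1ccccc1 | intermediate
4 | ethyl 2-methylacetoacetate | CCOC(=O)C(C)C(C)=O | starting material
5 | methoxyacetyl chloride | COCC(=O)Cl | starting material
6 | ethyl (Z)-3-(2-methoxyacetoxy)-2-methylbut-2-enoate | CCOC(=O)/C(C)=C(\OC(=O)COC)C | intermediate
7 | 4-hydroxy-3-methoxy-5,6-dimethyl-2H-pyran-2-one | COC1=C(O)C(C)=C(C)OC1=O | intermediate
8 | dimethyl sulfate | COS(=O)(=O)OC | starting material (reagent)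
9 | (6-bromohexyl)benzene | BrCCCCCCc1ccccc1 | starting material
10 | lithium acetylide–ethylenediamine complex | [Li+].[C-]#C.NCCN | starting material (reagent)
11 | 8-phenyloct-1-yne | C#CCCCCCCc1ccccc1 | intermediate
12 | trimethylaluminum | C[Al](C)C | starting material (reagent)
13 | iodine | II | starting material (reagent)

## Totals
Total steps: 6. Longest linear sequence: 4 steps (4 → 6 → 7 → 2 → 1). The side-chain branch is 3 steps (9 → 11 → 3).

## Three steps most likely to fail
1. **Step 6 (lateral zinc dienolate Negishi).** Competing C3 or C5 reactivity, self-condensation of the lithio-pyranone, or alkene isomerisation could lower the yield.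
   - Fallback: reverse the polarity. Convert **2** to 6-(bromomethyl)pyranone by lateral lithiation and quenching with a bromine source (BrCF2CF2Br). Then couple it with the alkenylalane from step 5 (before I2 quench) using Cu catalysis, in an allylic-type SN2 coupling.
2. **Step 2 (Dieckmann of the enol ester).** O→C acyl migration, or reversion by attack of the base on the acyl group, could compete with ring closure.
   - Fallback: build the ring by Ru(II)- or Rh(III)-catalysed oxidative annulation of 2,3-dimethoxyacrylic acid with 2-butyne. This gives **2** directly, and the symmetric alkyne removes any regiochemistry problem.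
3. **Step 1 (O- versus C-acylation, enol-ester geometry).** C-acylation would give a quaternary dead-end, and the E-enol ester cannot cyclise.
   - Fallback: make 4-hydroxy-5,6-dimethyl-2-pyranone from the 3-methylpentane-2,4-dione dianion and dimethyl carbonate, followed by base-mediated lactonisation. Then install the 3-OMe by C3 iodination (NIS) and Cu-catalysed methoxylation (CuI/phenanthroline, NaOMe), and methylate O4 as in step 3.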